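Ring B of the target carries its methyl-bearing fusion carbon C10 1,4 to C7, so it can be written as an achiral 4-methyl-4-alkylcyclohexa-2,5-dienone with a mirror plane through C7 and C10. The route rests on the C4–C5 disconnection: a chiral primary amine converts the racemic α-methyl aldehyde at the end of a three-carbon tether on C10 into an enamine that attacks C5, one of the two equivalent β-carbons, closing ring A and fixing C5 and C10 (cis, as in the target) in one operation. The precursor is the dienone bearing a 4-methyl-5-oxopentyl chain; the surviving C7–C8–C9 enone then accepts the C8 methyl and the C9 side chain.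

Key step: step 5

Numbering used: labdane-style (C4 = gem-dimethyl carbon, C5 = fusion CH, C10 = fusion C–CH3, C8=C9 = ring alkene, C11 onward = side chain).
Remark on the structures: the target SMILES encodes a cis ring fusion (5R,10S; H on C5 and CH3 on C10 on the same face) and a (2R) ester α-carbon; the key-step product has the same fusion configuration, and no structure needed correcting.
Assumption: the sense in which a given cinchona amine selects between the two enone arms cannot be assigned in advance; the pseudo-enantiomer that leads to 9 as drawn is found by a test reaction.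
Remark: the C4 epimer drawn for 9, 10 and 13–18 is arbitrary, since C4 becomes the gem-dimethyl carbon in step 10.

Step 1
Reactants: 1 2,6-dimethylhept-5-enal (racemic); 2 but-3-en-2-one
Product: 3 4-methyl-4-(4-methylpent-3-en-1-yl)cyclohex-2-en-1-one (racemic)
Conditions: KOH (0.2 equiv), MeOH/H2O, 0 °C, slow addition of 2, then 65 °C
Reagents that add atoms: none
Why: Base-mediated Robinson annulation, in which the aldehyde enolate adds through its branched α-carbon to the vinyl ketone (creating the quaternary carbon that becomes C10) and the methyl ketone then closes onto the aldehyde by aldol condensation; the product is racemic, which is immaterial because step 2 removes the stereocentre.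

Step 2
Reactants: 3 4-methyl-4-(4-methylpent-3-en-1-yl)cyclohex-2-en-1-one
Product: 5 4-methyl-4-(4-methylpent-3-en-1-yl)cyclohexa-2,5-dien-1-one, via silyl dienol ether 4 (not isolated)
Conditions: Me3SiOTf, Et3N, CH2Cl2, 0 °C; concentrate; Pd(OAc)2 (1.05 equiv), MeCN, 25 °C
Reagents that add atoms: none
Why: Soft enolisation can only occur at the α′-CH2 because the γ-carbon is quaternary, and Saegusa–Ito oxidation of the resulting cross-conjugated silyl dienol ether with divalent palladium installs the second ring alkene to give the achiral dienone without touching the isolated trisubstituted alkene.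

Step 3
Reactants: 5 4-methyl-4-(4-methylpent-3-en-1-yl)cyclohexa-2,5-dien-1-one
Product: 7 (2E)-2-methyl-5-(1-methyl-4-oxocyclohexa-2,5-dien-1-yl)pent-2-enal, via allylic alcohol 6 (not isolated)
Conditions: SeO2 (0.3 equiv), t-BuOOH (3 equiv), salicylic acid (0.1 equiv), CH2Cl2, 25 °C; then MnO2, CH2Cl2, 25 °C
Reagents that add atoms: selenium dioxide (O=[Se]=O), reoxidised by tert-butyl hydroperoxide (CC(C)(C)OO)
Why: Riley allylic oxidation (ene reaction of SeO2 followed by a 2,3-sigmatropic shift) should hydroxylate the (E)-methyl of the gem-dimethyl alkene selectively, the dienone having no enolisable position to compete, and MnO2 then takes the allylic alcohol on to the enal.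

Step 4
Reactants: 7 (2E)-2-methyl-5-(1-methyl-4-oxocyclohexa-2,5-dien-1-yl)pent-2-enal
Product: 8 2-methyl-5-(1-methyl-4-oxocyclohexa-2,5-dien-1-yl)pentanal (racemic; identical with 4-methyl-4-(4-methyl-5-oxopentyl)cyclohexa-2,5-dien-1-one)
Conditions: diethyl 2,6-dimethyl-1,4-dihydropyridine-3,5-dicarboxylate (1.1 equiv), Bn2NH·CF3CO2H (10 mol%), THF, 20 °C
Reagents that add atoms: none
Why: Organocatalytic transfer hydrogenation, in which the ammonium salt activates only the enal as an iminium ion and the Hantzsch ester delivers hydride to its β-carbon, should give the racemic α-methyl aldehyde while the cross-conjugated dienone is not activated and the hindered secondary-amine enamine of an α-branched aldehyde is too poor a nucleophile to cyclise prematurely.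

Step 5
Reactants: 8 2-methyl-5-(1-methyl-4-oxocyclohexa-2,5-dien-1-yl)pentanal
Product: 9 (1R,4aR,8aS)-1,4a-dimethyl-7-oxo-1,2,3,4,4a,7,8,8a-octahydronaphthalene-1-carbaldehyde (cis-fused; either C1 epimer serves)
Conditions: 9-amino-9-deoxy-epi-quinidine or 9-amino-9-deoxy-epi-quinine (20 mol%; pseudo-enantiomer chosen for the 4aR,8aS product), PhCO2H (40 mol%), H2O (2 equiv), toluene, 25–40 °C
Reagents that add atoms: none
Why: The primary amine condenses with either enantiomer of 8 to give one trisubstituted enamine, so the racemic α-centre is funnelled into a single nucleophile whose carbon C4 adds to the β-carbon C5 of one enone arm, after which the enol tautomerises and the iminium ion is hydrolysed to release 9 and the catalyst. The closest known reaction is the amine-catalysed desymmetrising intramolecular Michael addition of aldehyde-tethered 4,4-disubstituted cyclohexadienones, combined with primary-amine enamine catalysis as used for α-branched aldehydes. Ring A is closed in a 6-exo-trig mode. C5 and C10 are fixed together by the catalyst's choice between the two enantiotopic enone arms, their cis relationship is enforced because a tether anchored on C10 can reach C5 only on its own face of the flat dienone, and C4 is set by enamine geometry but is irrelevant because it later becomes the gem-dimethyl carbon. The step needs enantiotopic-group selectivity (C5 against C9), which the chiral amine and its acid partner must supply, and the substrate secures the rest because the product aldehyde is α-quaternary and can neither form an enamine again nor epimerise.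

Step 6
Reactants: 9 (1R,4aR,8aS)-1,4a-dimethyl-7-oxo-1,2,3,4,4a,7,8,8a-octahydronaphthalene-1-carbaldehyde
Product: 10 (4aR,8R,8aS)-8-(1,3-dioxolan-2-yl)-4a,8-dimethyl-4a,5,6,7,8,8a-hexahydronaphthalen-2(1H)-one
Conditions: Me3SiOCH2CH2OSiMe3 (1.5 equiv), Me3SiOTf (5 mol%), CH2Cl2, −78 to −30 °C; pyridine quench
Reagents that add atoms: 1,2-bis(trimethylsilyloxy)ethane (C[Si](C)(C)OCCO[Si](C)(C)C)
Why: Noyori acetalisation under silyl triflate catalysis at low temperature is selective for aldehydes over conjugated ketones, so the C4 formyl group should be masked against the organometallic steps while the enone stays free.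

Step 7
Reactants: 10 (4aR,8R,8aS)-8-(1,3-dioxolan-2-yl)-4a,8-dimethyl-4a,5,6,7,8,8a-hexahydronaphthalen-2(1H)-one; 11 (3-bromopropoxy)(tert-butyl)dimethylsilane
Product: 14 (4aR,8R,8aS)-4-{3-[(tert-butyldimethylsilyl)oxy]propyl}-8-(1,3-dioxolan-2-yl)-3,4a,8-trimethyl-3,4,4a,5,6,7,8,8a-octahydronaphthalen-2(1H)-one (C3/C4 isomer mixture), via Grignard reagent 12 (not isolated), via magnesium enolate 13 (not isolated)
Conditions: 11, Mg, THF, 40 °C; CuBr·SMe2 (15 mol%), THF, −40 °C, add 10; then MeI (excess), DMPU, −40 to 0 °C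
Reagents that add atoms: iodomethane (CI)
Why: Copper-catalysed conjugate addition of the Grignard reagent should deliver the chain to C9 and leave a regiodefined magnesium enolate that is C-methylated at C8 (tandem conjugate addition–enolate alkylation); the two new centres need no control because both become sp2 in step 8.

Step 8
Reactants: 14 (4aR,8R,8aS)-4-{3-[(tert-butyldimethylsilyl)oxy]propyl}-8-(1,3-dioxolan-2-yl)-3,4a,8-trimethyl-3,4,4a,5,6,7,8,8a-octahydronaphthalen-2(1H)-one
Product: 16 (4aS,8R,8aS)-4-{3-[(tert-butyldimethylsilyl)oxy]propyl}-8-(1,3-dioxolan-2-yl)-3,4a,8-trimethyl-4a,5,6,7,8,8a-hexahydronaphthalen-2(1H)-one, via silyl enol ether 15 (not isolated)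
Conditions: Me3SiCl, NaI, Et3N (excess), MeCN, 25 °C; pentane extraction; Pd(OAc)2 (1.1 equiv), MeCN, 25 °C
Reagents that add atoms: none
Why: Equilibrating silylation (Me3SiI generated in the flask, kept basic by excess Et3N so that the dioxolane and silyl ether persist) should favour the more substituted C7=C8 silyl enol ether, and Saegusa–Ito oxidation with divalent palladium then gives the tetrasubstituted C8=C9 enone by β-hydride loss from C9.

Step 9
Reactants: 16 (4aS,8R,8aS)-4-{3-[(tert-butyldimethylsilyl)oxy]propyl}-8-(1,3-dioxolan-2-yl)-3,4a,8-trimethyl-4a,5,6,7,8,8a-hexahydronaphthalen-2(1H)-one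
Product: 18 3-[(4'aS,8'R,8'aS)-8'-(1,3-dithiolan-2-yl)-3',4'a,8'-trimethyl-4'a,5',6',7',8',8'a-hexahydro-1'H-spiro[1,3-dithiolane-2,2'-naphthalen]-4'-yl]propan-1-ol, via bis-dithiolane silyl ether 17 (not isolated)
Conditions: HSCH2CH2SH (6 equiv), BF3·OEt2, CH2Cl2, 0 to 25 °C; then MeOH, 25 °C
Reagents that add atoms: ethane-1,2-dithiol (SCCS)
Why: Lewis-acid-mediated thioacetalisation should convert the C7 enone carbonyl and, by acetal exchange, the C4 dioxolane into 1,3-dithiolanes while the fully substituted β-carbon C9 cannot accept a thiol in conjugate fashion, and methanol under the same acid then removes the silyl ether.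

Step 10
Reactants: 18 3-[(4'aS,8'R,8'aS)-8'-(1,3-dithiolan-2-yl)-3',4'a,8'-trimethyl-4'a,5',6',7',8',8'a-hexahydro-1'H-spiro[1,3-dithiolane-2,2'-naphthalen]-4'-yl]propan-1-ol
Product: 19 3-[(4aR,8aS)-2,5,5,8a-tetramethyl-3,4,4a,5,6,7,8,8a-octahydronaphthalen-1-yl]propan-1-ol
Conditions: Raney Ni (W-2 grade, deactivated in acetone), EtOH/THF, 25–50 °C
Reagents that add atoms: none
Why: Mozingo reduction, in which hydrogen-loaded Raney nickel cleaves all four C–S bonds, should turn C7 into CH2 and the C4 dithiolane into the second C4 methyl (which removes the C4 stereocentre), while the tetrasubstituted alkene resists hydrogenation and hydrogen is expected at the less hindered allylic terminus C7.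

Step 11
Reactants: 19 3-[(4aR,8aS)-2,5,5,8a-tetramethyl-3,4,4a,5,6,7,8,8a-octahydronaphthalen-1-yl]propan-1-ol
Product: 20 3-[(4aR,8aS)-2,5,5,8a-tetramethyl-3,4,4a,5,6,7,8,8a-octahydronaphthalen-1-yl]propanal
Conditions: Dess–Martin periodinane, NaHCO3, CH2Cl2, 0 to 25 °C
Reagents that add atoms: none
Why: Dess–Martin oxidation of the primary alcohol under buffered conditions should give the aldehyde without affecting the tetrasubstituted alkene.

Step 12
Reactants: 20 3-[(4aR,8aS)-2,5,5,8a-tetramethyl-3,4,4a,5,6,7,8,8a-octahydronaphthalen-1-yl]propanal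
Product: 21 4-[(4aR,8aS)-2,5,5,8a-tetramethyl-3,4,4a,5,6,7,8,8a-octahydronaphthalen-1-yl]but-1-yne
Conditions: dimethyl (1-diazo-2-oxopropyl)phosphonate, K2CO3, MeOH, 0 to 25 °C
Reagents that add atoms: dimethyl (1-diazo-2-oxopropyl)phosphonate (CC(=O)C(=[N+]=[N-])P(=O)(OC)OC)
Why: The Ohira–Bestmann variant of the Seyferth–Gilbert homologation should convert the aldehyde into the terminal alkyne (C13≡C14) under mild carbonate conditions that leave the remote ring alkene untouched.

Step 13
Reactants: 22 methyl (2S)-3-hydroxy-2-methylpropanoate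
Product: 23 methyl (2S)-3-[(tert-butyldimethylsilyl)oxy]-2-methylpropanoate
Conditions: t-BuMe2SiCl, imidazole, CH2Cl2, 25 °C
Reagents that add atoms: tert-butyldimethylsilyl chloride (CC(C)(C)[Si](C)(C)Cl)
Why: Standard silylation of the primary alcohol, in which the stereocentre is not involved.

Step 14
Reactants: 23 methyl (2S)-3-[(tert-butyldimethylsilyl)oxy]-2-methylpropanoate
Product: 24 (2S)-3-[(tert-butyldimethylsilyl)oxy]-2-methylpropanal
Conditions: i-Bu2AlH (1.05 equiv), CH2Cl2, −78 °C; aqueous KNaC4H4O6 (potassium sodium tartrate) work-up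
Reagents that add atoms: none
Why: Partial reduction of the ester at low temperature should stop at the tetrahedral aluminium hemiacetal, which releases the aldehyde on work-up with the α-stereocentre intact.

Step 15
Reactants: 24 (2S)-3-[(tert-butyldimethylsilyl)oxy]-2-methylpropanal
Product: 25 tert-butyl{[(2R,3E)-4-iodo-2-methylbut-3-en-1-yl]oxy}dimethylsilane
Conditions: CrCl2 (6 equiv), CHI3 (2 equiv), THF/dioxane, 0 to 25 °C
Reagents that add atoms: iodoform (IC(I)I)
Why: Takai olefination, in which the geminal dichromium species from iodoform adds to the aldehyde and eliminates, should give the (E)-vinyl iodide under non-basic conditions that preserve the α-stereocentre (the descriptor changes to R only because the priorities change).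

Step 16
Reactants: 21 4-[(4aR,8aS)-2,5,5,8a-tetramethyl-3,4,4a,5,6,7,8,8a-octahydronaphthalen-1-yl]but-1-yne; 25 tert-butyl{[(2R,3E)-4-iodo-2-methylbut-3-en-1-yl]oxy}dimethylsilane
Product: 27 tert-butyl{[(2R,3E,5E)-2,6-dimethyl-8-[(4aR,8aS)-2,5,5,8a-tetramethyl-3,4,4a,5,6,7,8,8a-octahydronaphthalen-1-yl]octa-3,5-dien-1-yl]oxy}dimethylsilane, via alkenylalane 26 (not isolated)
Conditions: Me3Al (2.5 equiv), Cp2ZrCl2 (0.25 equiv), CH2Cl2, 0 to 25 °C; volatiles removed; 25, Pd(PPh3)4 (5 mol%), ZnCl2 (1 equiv), THF, 25 °C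
Reagents that add atoms: trimethylaluminium (C[Al](C)C)
Why: Negishi zirconium-catalysed carboalumination adds methyl and aluminium syn across the terminal alkyne with the methyl on the internal carbon, and the resulting (E)-alkenylalane should cross-couple with the vinyl iodide under zerovalent-palladium catalysis (Negishi coupling, ZnCl2 as promoter) with retention of both alkene geometries.

Step 17
Reactants: 27 tert-butyl{[(2R,3E,5E)-2,6-dimethyl-8-[(4aR,8aS)-2,5,5,8a-tetramethyl-3,4,4a,5,6,7,8,8a-octahydronaphthalen-1-yl]octa-3,5-dien-1-yl]oxy}dimethylsilane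
Product: 28 (2R,3E,5E)-2,6-dimethyl-8-[(4aR,8aS)-2,5,5,8a-tetramethyl-3,4,4a,5,6,7,8,8a-octahydronaphthalen-1-yl]octa-3,5-dien-1-ol
Conditions: Bu4NF, THF, 0 to 25 °C
Reagents that add atoms: none
Why: Fluoride-mediated desilylation should free the primary alcohol, the neighbouring stereocentre being only allylic at this stage and not at risk.

Step 18
Reactants: 28 (2R,3E,5E)-2,6-dimethyl-8-[(4aR,8aS)-2,5,5,8a-tetramethyl-3,4,4a,5,6,7,8,8a-octahydronaphthalen-1-yl]octa-3,5-dien-1-ol
Product: 30 (2R,3E,5E)-2,6-dimethyl-8-[(4aR,8aS)-2,5,5,8a-tetramethyl-3,4,4a,5,6,7,8,8a-octahydronaphthalen-1-yl]octa-3,5-dienoic acid, via aldehyde 29 (not isolated)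
Conditions: Dess–Martin periodinane, NaHCO3, CH2Cl2, 0 °C; then NaClO2, NaH2PO4, 2-methylbut-2-ene, t-BuOH/H2O, 0 °C
Reagents that add atoms: sodium chlorite ([Na+].[O-]Cl=O)
Why: Dess–Martin oxidation followed directly by Pinnick oxidation of the unpurified aldehyde should give the acid under buffered conditions chosen to avoid enolisation of the doubly activated C2 centre and migration of the diene into conjugation, the alkene scavenger protecting the electron-rich alkenes from hypochlorite.

Step 19
Reactants: 30 (2R,3E,5E)-2,6-dimethyl-8-[(4aR,8aS)-2,5,5,8a-tetramethyl-3,4,4a,5,6,7,8,8a-octahydronaphthalen-1-yl]octa-3,5-dienoic acid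
Product: 31 methyl (2R,3E,5E)-2,6-dimethyl-8-[(4aR,8aS)-2,5,5,8a-tetramethyl-3,4,4a,5,6,7,8,8a-octahydronaphthalen-1-yl]octa-3,5-dienoate (target)
Conditions: Me3SiCHN2, MeOH/toluene, 0 °C
Reagents that add atoms: (trimethylsilyl)diazomethane (C[Si](C)(C)C=[N+]=[N-])
Why: Methyl ester formation with (trimethylsilyl)diazomethane in methanol proceeds under neutral conditions, so the base-sensitive C2 centre and the β,γ-unsaturated diene ester should not be disturbed.

Compound list
1 | 2,6-dimethylhept-5-enal (racemic) | CC(C)=CCCC(C)C=O | starting material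
2 | but-3-en-2-one | CC(=O)C=C | starting material
3 | 4-methyl-4-(4-methylpent-3-en-1-yl)cyclohex-2-en-1-one (racemic) | CC(C)=CCCC1(C)C=CC(=O)CC1 | intermediate
4 | trimethyl{[4-methyl-4-(4-methylpent-3-en-1-yl)cyclohexa-1,5-dien-1-yl]oxy}silane | CC(C)=CCCC1(C)C=CC(O[Si](C)(C)C)=CC1 | intermediate (not isolated)
5 | 4-methyl-4-(4-methylpent-3-en-1-yl)cyclohexa-2,5-dien-1-one | CC(C)=CCCC1(C)C=CC(=O)C=C1 | intermediate
6 | 4-[(3E)-5-hydroxy-4-methylpent-3-en-1-yl]-4-methylcyclohexa-2,5-dien-1-one | OC/C(C)=C/CCC1(C)C=CC(=O)C=C1 | intermediate (not isolated)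
7 | (2E)-2-methyl-5-(1-methyl-4-oxocyclohexa-2,5-dien-1-yl)pent-2-enal | O=C/C(C)=C/CCC1(C)C=CC(=O)C=C1 | intermediate
8 | 2-methyl-5-(1-methyl-4-oxocyclohexa-2,5-dien-1-yl)pentanal, racemic (= 4-methyl-4-(4-methyl-5-oxopentyl)cyclohexa-2,5-dien-1-one) | O=CC(C)CCCC1(C)C=CC(=O)C=C1 | intermediate (key-step precursor)
9 | (1R,4aR,8aS)-1,4a-dimethyl-7-oxo-1,2,3,4,4a,7,8,8a-octahydronaphthalene-1-carbaldehyde, cis-fused (C1 epimer arbitrary) | C1=CC(=O)C[C@@H]2[C@](C)(C=O)CCC[C@]12C | intermediate (key-step product)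
10 | (4aR,8R,8aS)-8-(1,3-dioxolan-2-yl)-4a,8-dimethyl-4a,5,6,7,8,8a-hexahydronaphthalen-2(1H)-one | C1=CC(=O)C[C@@H]2[C@](C)(C3OCCO3)CCC[C@]12C | intermediate
11 | (3-bromopropoxy)(tert-butyl)dimethylsilane | BrCCCO[Si](C)(C)C(C)(C)C | starting material
12 | {3-[(tert-butyldimethylsilyl)oxy]propyl}magnesium bromide | Br[Mg]CCCO[Si](C)(C)C(C)(C)C | intermediate (not isolated)
13 | bromomagnesium (4aR,8R,8aS)-4-{3-[(tert-butyldimethylsilyl)oxy]propyl}-8-(1,3-dioxolan-2-yl)-4a,8-dimethyl-1,4,4a,5,6,7,8,8a-octahydronaphthalen-2-olate (C4 not assigned) | C1(CCCO[Si](C)(C)C(C)(C)C)C=C(O[Mg]Br)C[C@@H]2[C@](C)(C3OCCO3)CCC[C@]12C | intermediate (not isolated)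
14 | (4aR,8R,8aS)-4-{3-[(tert-butyldimethylsilyl)oxy]propyl}-8-(1,3-dioxolan-2-yl)-3,4a,8-trimethyl-3,4,4a,5,6,7,8,8a-octahydronaphthalen-2(1H)-one (C3 and C4 not assigned; both become sp2) | C1(CCCO[Si](C)(C)C(C)(C)C)C(C)C(=O)C[C@@H]2[C@](C)(C3OCCO3)CCC[C@]12C | intermediate
15 | tert-butyl{3-[(4aR,8R,8aS)-8-(1,3-dioxolan-2-yl)-3,4a,8-trimethyl-2-[(trimethylsilyl)oxy]-1,4,4a,5,6,7,8,8a-octahydronaphthalen-4-yl]propoxy}dimethylsilane (C4 not assigned) | C1(CCCO[Si](C)(C)C(C)(C)C)C(C)=C(O[Si](C)(C)C)C[C@@H]2[C@](C)(C3OCCO3)CCC[C@]12C | intermediate (not isolated)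
16 | (4aS,8R,8aS)-4-{3-[(tert-butyldimethylsilyl)oxy]propyl}-8-(1,3-dioxolan-2-yl)-3,4a,8-trimethyl-4a,5,6,7,8,8a-hexahydronaphthalen-2(1H)-one | C1(CCCO[Si](C)(C)C(C)(C)C)=C(C)C(=O)C[C@@H]2[C@](C)(C3OCCO3)CCC[C@]12C | intermediate
17 | tert-butyldimethylsilyl ether of 18 | C1(CCCO[Si](C)(C)C(C)(C)C)=C(C)C3(SCCS3)C[C@@H]2[C@](C)(C3SCCS3)CCC[C@]12C | intermediate (not isolated)
18 | 3-[(4'aS,8'R,8'aS)-8'-(1,3-dithiolan-2-yl)-3',4'a,8'-trimethyl-4'a,5',6',7',8',8'a-hexahydro-1'H-spiro[1,3-dithiolane-2,2'-naphthalen]-4'-yl]propan-1-ol | C1(CCCO)=C(C)C3(SCCS3)C[C@@H]2[C@](C)(C3SCCS3)CCC[C@]12C | intermediate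
19 | 3-[(4aR,8aS)-2,5,5,8a-tetramethyl-3,4,4a,5,6,7,8,8a-octahydronaphthalen-1-yl]propan-1-ol | OCCCC1=C(C)CC[C@@H]2C(C)(C)CCC[C@]12C | intermediate
20 | 3-[(4aR,8aS)-2,5,5,8a-tetramethyl-3,4,4a,5,6,7,8,8a-octahydronaphthalen-1-yl]propanal | O=CCCC1=C(C)CC[C@@H]2C(C)(C)CCC[C@]12C | intermediate
21 | 4-[(4aR,8aS)-2,5,5,8a-tetramethyl-3,4,4a,5,6,7,8,8a-octahydronaphthalen-1-yl]but-1-yne | C#CCCC1=C(C)CC[C@@H]2C(C)(C)CCC[C@]12C | intermediate
22 | methyl (2S)-3-hydroxy-2-methylpropanoate | COC(=O)[C@@H](C)CO | starting material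
23 | methyl (2S)-3-[(tert-butyldimethylsilyl)oxy]-2-methylpropanoate | COC(=O)[C@@H](C)CO[Si](C)(C)C(C)(C)C | intermediate
24 | (2S)-3-[(tert-butyldimethylsilyl)oxy]-2-methylpropanal | O=C[C@@H](C)CO[Si](C)(C)C(C)(C)C | intermediate
25 | tert-butyl{[(2R,3E)-4-iodo-2-methylbut-3-en-1-yl]oxy}dimethylsilane | I/C=C/[C@@H](C)CO[Si](C)(C)C(C)(C)C | intermediate
26 | dimethyl{(1E)-2-methyl-4-[(4aR,8aS)-2,5,5,8a-tetramethyl-3,4,4a,5,6,7,8,8a-octahydronaphthalen-1-yl]but-1-en-1-yl}alumane | C[Al](C)/C=C(\C)CCC1=C(C)CC[C@@H]2C(C)(C)CCC[C@]12C | intermediate (not isolated)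
27 | tert-butyl{[(2R,3E,5E)-2,6-dimethyl-8-[(4aR,8aS)-2,5,5,8a-tetramethyl-3,4,4a,5,6,7,8,8a-octahydronaphthalen-1-yl]octa-3,5-dien-1-yl]oxy}dimethylsilane | CC(C)(C)[Si](C)(C)OC[C@H](C)/C=C/C=C(\C)CCC1=C(C)CC[C@@H]2C(C)(C)CCC[C@]12C | intermediate
28 | (2R,3E,5E)-2,6-dimethyl-8-[(4aR,8aS)-2,5,5,8a-tetramethyl-3,4,4a,5,6,7,8,8a-octahydronaphthalen-1-yl]octa-3,5-dien-1-ol | OC[C@H](C)/C=C/C=C(\C)CCC1=C(C)CC[C@@H]2C(C)(C)CCC[C@]12C | intermediate
29 | (2R,3E,5E)-2,6-dimethyl-8-[(4aR,8aS)-2,5,5,8a-tetramethyl-3,4,4a,5,6,7,8,8a-octahydronaphthalen-1-yl]octa-3,5-dienal | O=C[C@H](C)/C=C/C=C(\C)CCC1=C(C)CC[C@@H]2C(C)(C)CCC[C@]12C | intermediate (not isolated)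
30 | (2R,3E,5E)-2,6-dimethyl-8-[(4aR,8aS)-2,5,5,8a-tetramethyl-3,4,4a,5,6,7,8,8a-octahydronaphthalen-1-yl]octa-3,5-dienoic acid | OC(=O)[C@H](C)/C=C/C=C(\C)CCC1=C(C)CC[C@@H]2C(C)(C)CCC[C@]12C | intermediate
31 | methyl (2R,3E,5E)-2,6-dimethyl-8-[(4aR,8aS)-2,5,5,8a-tetramethyl-3,4,4a,5,6,7,8,8a-octahydronaphthalen-1-yl]octa-3,5-dienoate | COC(=O)[C@H](C)/C=C/C=C(\C)CCC1=C(C)CC[C@@H]2C(C)(C)CCC[C@]12C | target

Total step count: 19.
Longest linear sequence: 16 steps (steps 1–12, then 16–19); the side-chain fragment takes steps 13–15.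

Steps most likely to fail

Step 5 (key step). The amine may discriminate poorly between the two enantiotopic enone arms, the α-quaternary product aldehyde may hold the primary amine as an imine and stall turnover, or a non-selective background closure may compete. The fallback replaces catalytic control by a stoichiometric chiral imine (deracemising chiral-imine Michael addition). It sets out from 8, which is condensed with (1S)-1-phenylethanamine over molecular sieves to the imine (2RS)-2-methyl-5-(1-methyl-4-oxocyclohexa-2,5-dien-1-yl)-N-[(1S)-1-phenylethyl]pentan-1-imine F1. On warming in THF its secondary-enamine tautomer should add to one dienone arm through a compact cyclic transition state with internal proton transfer, giving the cyclised N-[(1S)-1-phenylethyl]imine of 9 F2. The fusion diastereomers can be separated at this stage, and mild aqueous acetic acid then hydrolyses F2 and the route is rejoined at 9. The antipodal amine would be used if the sense is opposite.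

Step 8. Silylation may occur on the C6 side, after which palladium oxidation would give the C5=C6 enone and erase the C5 centre, or β-hydride loss may run toward the C8 methyl. The fallback makes the enol ether regiospecifically by introducing the methyl group before the chain. It sets out from 10, which is α-iodinated (I2, pyridine, CH2Cl2) to (4aS,8R,8aS)-8-(1,3-dioxolan-2-yl)-3-iodo-4a,8-dimethyl-4a,5,6,7,8,8a-hexahydronaphthalen-2(1H)-one F3. Stille methylation (Me4Sn, Pd2(dba)3, AsPh3, CuI, NMP) gives (4aR,8R,8aS)-8-(1,3-dioxolan-2-yl)-3,4a,8-trimethyl-4a,5,6,7,8,8a-hexahydronaphthalen-2(1H)-one F4. Copper-catalysed addition of 12 to F4 in the presence of Me3SiCl traps the enolate where it forms, so the route is rejoined at 15, which is oxidised with Pd(OAc)2 to 16 as before.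

Step 10. The ring alkene may migrate from C8=C9 into C7=C8 through the allylic intermediate on nickel, or be partly saturated. The fallback separates the two reductions and sets out from 16:
- Luche reduction (NaBH4, CeCl3·7H2O, MeOH) gives the allylic alcohol (4aS,8R,8aS)-4-{3-[(tert-butyldimethylsilyl)oxy]propyl}-8-(1,3-dioxolan-2-yl)-3,4a,8-trimethyl-1,2,4a,5,6,7,8,8a-octahydronaphthalen-2-ol F5.
- Phosphorylation (n-BuLi, ClP(O)(OEt)2) gives its diethyl phosphate F6.
- Dissolving-metal cleavage (Li, EtNH2, t-BuOH) should protonate the allyl anion at the less substituted C7 and give tert-butyl{3-[(4aS,5R,8aS)-5-(1,3-dioxolan-2-yl)-2,5,8a-trimethyl-3,4,4a,5,6,7,8,8a-octahydronaphthalen-1-yl]propoxy}dimethylsilane F7.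
- Aqueous HCl in THF removes the dioxolane and the silyl ether to give (1R,4aS,8aS)-5-(3-hydroxypropyl)-1,4a,6-trimethyl-1,2,3,4,4a,7,8,8a-octahydronaphthalene-1-carbaldehyde F8.
- Wolff–Kishner reduction (N2H4·H2O, KOH, diethylene glycol, 200 °C) through the hydrazone of F8 F9 converts the formyl group into the second C4 methyl, and the route is rejoined at 19.

Further compounds
F1 | step 5 | (2RS)-2-methyl-5-(1-methyl-4-oxocyclohexa-2,5-dien-1-yl)-N-[(1S)-1-phenylethyl]pentan-1-imine | C[C@H](N=CC(C)CCCC1(C)C=CC(=O)C=C1)c1ccccc1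
F2 | step 5 | N-[(1S)-1-phenylethyl]imine of 9 | C1=CC(=O)C[C@@H]2[C@](C)(C=N[C@@H](C)c3ccccc3)CCC[C@]12C
F3 | step 8 | (4aS,8R,8aS)-8-(1,3-dioxolan-2-yl)-3-iodo-4a,8-dimethyl-4a,5,6,7,8,8a-hexahydronaphthalen-2(1H)-one | C1=C(I)C(=O)C[C@@H]2[C@](C)(C3OCCO3)CCC[C@]12C
F4 | step 8 | (4aR,8R,8aS)-8-(1,3-dioxolan-2-yl)-3,4a,8-trimethyl-4a,5,6,7,8,8a-hexahydronaphthalen-2(1H)-one | C1=C(C)C(=O)C[C@@H]2[C@](C)(C3OCCO3)CCC[C@]12C
F5 | step 10 | (4aS,8R,8aS)-4-{3-[(tert-butyldimethylsilyl)oxy]propyl}-8-(1,3-dioxolan-2-yl)-3,4a,8-trimethyl-1,2,4a,5,6,7,8,8a-octahydronaphthalen-2-ol (carbinol centre not assigned) | C1(CCCO[Si](C)(C)C(C)(C)C)=C(C)C(O)C[C@@H]2[C@](C)(C3OCCO3)CCC[C@]12C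
F6 | step 10 | diethyl phosphate of F5 | C1(CCCO[Si](C)(C)C(C)(C)C)=C(C)C(OP(=O)(OCC)OCC)C[C@@H]2[C@](C)(C3OCCO3)CCC[C@]12C
F7 | step 10 | tert-butyl{3-[(4aS,5R,8aS)-5-(1,3-dioxolan-2-yl)-2,5,8a-trimethyl-3,4,4a,5,6,7,8,8a-octahydronaphthalen-1-yl]propoxy}dimethylsilane | C1(CCCO[Si](C)(C)C(C)(C)C)=C(C)CC[C@@H]2[C@](C)(C3OCCO3)CCC[C@]12C
F8 | step 10 | (1R,4aS,8aS)-5-(3-hydroxypropyl)-1,4a,6-trimethyl-1,2,3,4,4a,7,8,8a-octahydronaphthalene-1-carbaldehyde | C1(CCCO)=C(C)CC[C@@H]2[C@](C)(C=O)CCC[C@]12C
F9 | step 10 | hydrazone of F8 | C1(CCCO)=C(C)CC[C@@H]2[C@](C)(C=NN)CCC[C@]12C
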